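The reading fell at 30 min, so for whoever took over the bench I reckoned Tuesday's, which I expected last, as a decay measured against that time.

| flask | substrate | coupling partner | remark | time |
|---|---|---|---|---|
| violet | 0.049 M | 0.18 M | run made earlier |  |
| teal | 0.27 M | 0.18 M | run made earlier |  |
| grey | 0.10 M | 0.26 M | run made earlier |  |
| Tuesday's | 0.30 M | 0.120 M |  | 30 min |
| Friday's | 0.060 M | 0.500 M |  | 30 min |
| Thursday's | 0.10 M | 0.250 M |  | 30 min |
| Saturday's | 0.40 M | 0.180 M |  | 30 min |
| Monday's | 0.10 M | 0.180 M |  | 30 min |
| Wednesday's | 0.15 M | 0.120 M |  | 30 min |

| run | time / min | target / % | substrate / % |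
|---|---|---|---|
| violet | 4.00 | 13.6 | 56.5 |
| violet | 8.00 | 26.8 | 47.8 |
| violet | 10.0 | 33.1 | 43.7 |
| violet | 15.0 | 41.5 | 37.5 |
| violet | 20.0 | 51.3 | 31.1 |
| teal | 1.50 | 2.9 | 70.7 |
| teal | 3.00 | 8.5 | 66.2 |
| teal | 5.00 | 13.1 | 62.0 |
| teal | 8.00 | 19.7 | 53.5 |
| teal | 12.0 | 25.7 | 48.7 |
| teal | 20.0 | 33.7 | 40.5 |
| grey | 2.00 | 9.7 | 54.8 |
| grey | 5.00 | 19.9 | 46.0 |
| grey | 10.0 | 35.1 | 34.0 |
| grey | 15.0 | 48.4 | 26.8 |
| grey | 20.0 | 56.4 | 21.5 |

(each reading ± 1 percentage point)

- a reading or a percentage of target counts all its forms, free or not
- a reading of substrate is of its free form alone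

- all flasks from highest to lowest amount of target, in percent of the substrate charged, at 30 min (Tuesday's / Friday's / Thursday's / Saturday's / Monday's / Wednesday's)
- the amount of target, in percent of the substrate charged of the flask you put first, at 30 min
- the amount of target, in percent of the substrate charged of the flask you put last, at 30 min

1. Tuesday's held 0.30 M substrate and 0.120 M coupling partner. I took one partner per target, and partner was the smaller charge, so I treated it as the limiting reagent, with a ceiling of 40.0% target.
2. In the teal run at 20.0 min, target read 33.7%, so 49.4% of the partner charge had not become target; I call this part unconverted. That gave a decay time of 28.4 min.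
3. I assumed this time scales inversely with the substrate charge. For Tuesday's, the partner time constant, the time in which unconverted partner falls by a factor of e, came to 25.6 min.
4. I computed target as the ceiling less a correction, the partner still unconverted: 12.4% of the substrate charged, leaving 27.6% in Tuesday's. The same reckoning gave Saturday's 35.6%, more than Tuesday's.
5. My note said to touch neither charge, since the ceiling was reckoned from both and the time constant from the substrate charge. It also said not to count missing substrate as target: in the teal run at 20.0 min, 25.8% stood in neither reading.

The forecast gave Friday's > Thursday's > Monday's > Wednesday's > Saturday's > Tuesday's, with Friday's at 84% (78% to 89%) and Tuesday's at 29% (26% to 33%), above my figure. Its words were: “In Tuesday's and Saturday's, partner runs short, which limits percent conversion.”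

The flasks gave Friday's > Thursday's > Monday's > Wednesday's > Saturday's > Tuesday's, with Friday's at 85.4% and Tuesday's at 29.4%, inside both forecast ranges. In Tuesday's, free partner stood at 18% of its own charge, and the gap below the ceiling was 11 percentage points, against my correction of 12.4%. At 300 min, the time constant of 25.6 min shrinks my correction to <0.001%, which puts my target on the ceiling; Tuesday's then held 40.0% target.

    substrate + coupling partner ⇌ loose adduct, settled at all times (K = 2.90 /M)
    loose adduct → target (k = 0.126 /min)
    substrate + target ⇌ idle adduct, settled at all times (K = 8.60 /M)

For Tuesday's read at 8.0 min, the same time constant of 25.6 min gives 10.7% target. The computed flask held 13.1% target.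

The runs come from a simulation on assumed constants; scatter was added.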